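**Plan**

- Retrosynthesis: ring C is opened at O1–C2 (cyclodehydration) and the chain is cut at C3–C4 (crossed Claisen). This leaves a ring A salicylate carrying C4 as its ester, and the ω-methoxy ketone of ring B (C2, C3). Ring A is then cut at C5–C6 and C8–C8a.
- Enabling feature: C6(OMe)–C7(OH)–C8(OMe) of ring A is 1,3-dimethoxyacetone, whose carbonyl oxygen ends as the 7-hydroxyl. C5(OMe)–C4a–C8a(O1), with C4 on C4a, is a (dimethoxymethylidene)malonate: acetal carbon, central carbon and one ester carbonyl, the second ester being C4.
- Forward order: ring A is built first by a (3+3) annulation of these two open-chain pieces and its two hydroxyls are masked as MOM ethers. Ring B with C2–C3 is then joined at C3–C4, and ring C closes last in the acid step that also frees the three phenols.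
- Stereochemistry: the target is achiral. The sp3 centres that appear on the way are racemic and enolisable, and vanish on aromatisation or dehydration.

Key step: step 4

Assumption: 1-bromo-4-(methoxymethoxy)benzene and N,2-dimethoxy-N-methylacetamide are taken as purchasable. Flavone numbering is used for the atoms of the target.

**Route**

Step 1
Reactants: 1 1,3-dimethoxypropan-2-ol
Product: 2 1,3-dimethoxypropan-2-one
Conditions: (COCl)2, DMSO, CH2Cl2, −78 °C; Et3N, −78 °C to rt; filtration, distillation
Reagents that add atoms: none
Why: Swern oxidation should convert the unhindered secondary alcohol into the ketone without over-oxidation, and the non-aqueous work-up suits a water-miscible product.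

Step 2
Reactants: 3 dimethyl propanedioate (dimethyl malonate)
Product: 5 dimethyl 2-[bis(methylsulfanyl)methylidene]propanedioate, via dipotassium dithiolate 4 (not isolated)
Conditions: CS2, K2CO3, DMF, rt; then MeI, 0 °C to rt
Reagents that add atoms: carbon disulfide, S=C=S; iodomethane, CI
Why: The malonate carbanion adds to CS2 and the resulting dithiolate is S-methylated twice, the standard ketene dithioacetal synthesis from an active methylene compound.

Step 3
Reactants: 5 dimethyl 2-[bis(methylsulfanyl)methylidene]propanedioate
Product: 6 dimethyl 2-(dimethoxymethylidene)propanedioate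
Conditions: NaOMe (2.5 equiv), MeOH, 0 °C to 65 °C; 1 M HCl to pH 7 at 0 °C; distillation under reduced pressure
Reagents that add atoms: sodium methoxide, C[O-].[Na+]
Why: Two consecutive addition–elimination events (nucleophilic vinylic substitution) at the push–pull carbon should replace both methylsulfanyl groups, the less basic thiolate being the better leaving group and ester exchange with methoxide being degenerate.

Step 4
Reactants: 2 1,3-dimethoxypropan-2-one; 6 dimethyl 2-(dimethoxymethylidene)propanedioate
Product: 8 methyl 2,4-dihydroxy-3,5,6-trimethoxybenzoate, via open-chain keto alkene 7 (not isolated)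
Conditions: NaOMe (3 equiv), MeOH, 65 °C, 2 added slowly; then 1 M HCl
Reagents that add atoms: none
Why: Proposed new method: methoxide generates the enolate of 2 reversibly, whose α-carbon adds to the acetal carbon of the push–pull alkene 6 and expels methoxide (addition–elimination), forming the future C5–C6 bond and giving 7; proton transfer to the other α-carbon then allows a Claisen (Dieckmann-type) attack on the ester cis to the new chain, forming C8–C8a, and loss of methoxide with double enolisation should deliver the aromatic bis-phenoxide. The closest known reaction types are the base-mediated (3+3) phenol annulations of dialkyl ketones with α-acyl ketene dithioacetals and the condensations of acetonedicarboxylates with 1,3-dielectrophiles to resorcinols. Ring A closes by a 6-exo-trig acyl substitution, one ester of the malonate unit being necessarily cis to the side chain. No stereocentre is created, since the single sp3 centre of 7 is lost on aromatisation. The step needs C- rather than O-attack of the enolates, and under methanolic NaOMe the O-acylation product (an α-pyrone) and the aldol dimer of 2 can revert, whereas the arene bis-phenoxide is an irreversible sink. No regiochemical choice arises because 2 and the malonate unit of 6 are each symmetric, and every alkoxide exchange is degenerate because all ester and ether groups are methyl.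

Step 5
Reactants: 8 methyl 2,4-dihydroxy-3,5,6-trimethoxybenzoate
Product: 9 methyl 3,5,6-trimethoxy-2,4-bis(methoxymethoxy)benzoate
Conditions: NaH (2.5 equiv), DMF, 0 °C; MOMCl (2.5 equiv), 0 °C to rt
Reagents that add atoms: chloromethyl methyl ether, COCCl
Why: Williamson-type O-alkylation of both sodium phenoxides should give the bis-MOM ether, NaH ensuring that the hydrogen-bonded 2-hydroxyl is fully deprotonated, and the ether removes the phenoxide deactivation of the ester for step 7.

Step 6
Reactants: 10 1-bromo-4-(methoxymethoxy)benzene; 11 N,2-dimethoxy-N-methylacetamide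
Product: 13 2-methoxy-1-[4-(methoxymethoxy)phenyl]ethan-1-one, via aryllithium 12 (not isolated)
Conditions: n-BuLi, THF, −78 °C; then 11, −78 °C to 0 °C; AcOH quench
Reagents that add atoms: none
Why: Bromine–lithium exchange followed by Weinreb ketone synthesis, in which the chelated tetrahedral adduct persists until the quench and so prevents double addition.

Step 7
Reactants: 9 methyl 3,5,6-trimethoxy-2,4-bis(methoxymethoxy)benzoate; 13 2-methoxy-1-[4-(methoxymethoxy)phenyl]ethan-1-one
Product: 14 2-methoxy-1-[4-(methoxymethoxy)phenyl]-3-[3,5,6-trimethoxy-2,4-bis(methoxymethoxy)phenyl]propane-1,3-dione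
Conditions: NaH (3 equiv), THF, 0 °C to 65 °C; AcOH quench
Reagents that add atoms: none
Why: Crossed Claisen condensation of the ketone enolate with a non-enolisable o-alkoxybenzoate, the classical entry to flavone 1,3-diketones, driven by deprotonation of the product; the methoxy-bearing carbon is formed racemic and is flattened in step 8.

Step 8
Reactants: 14 2-methoxy-1-[4-(methoxymethoxy)phenyl]-3-[3,5,6-trimethoxy-2,4-bis(methoxymethoxy)phenyl]propane-1,3-dione
Product: 16 7-hydroxy-2-(4-hydroxyphenyl)-3,5,6,8-tetramethoxy-4H-chromen-4-one, via free triphenol diketone 15 (not isolated)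
Conditions: conc. HCl, MeOH, 60 °C
Reagents that add atoms: none
Why: Acid-catalysed acetal exchange should cleave the three MOM ethers, and the liberated 2-hydroxyl, the only one ortho to a carbonyl, adds to the distal ketone (6-exo-trig) and dehydrates, the standard cyclodehydration of o-hydroxyaryl 1,3-diketones to flavones.

**Compound list**

1 | 1,3-dimethoxypropan-2-ol | COCC(O)COC | starting material
2 | 1,3-dimethoxypropan-2-one | COCC(=O)COC | intermediate
3 | dimethyl propanedioate (dimethyl malonate) | COC(=O)CC(=O)OC | starting material
4 | dipotassium 2,2-bis(methoxycarbonyl)ethene-1,1-bis(thiolate) | COC(=O)C(C(=O)OC)=C([S-])[S-].[K+].[K+] | intermediate (not isolated)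
5 | dimethyl 2-[bis(methylsulfanyl)methylidene]propanedioate | COC(=O)C(C(=O)OC)=C(SC)SC | intermediate
6 | dimethyl 2-(dimethoxymethylidene)propanedioate | COC(OC)=C(C(=O)OC)C(=O)OC | intermediate
7 | dimethyl 2-(1,2,4-trimethoxy-3-oxobutylidene)propanedioate (racemic) | COCC(=O)C(OC)C(OC)=C(C(=O)OC)C(=O)OC | intermediate (not isolated)
8 | methyl 2,4-dihydroxy-3,5,6-trimethoxybenzoate | COC(=O)c1c(O)c(OC)c(O)c(OC)c1OC | intermediate
9 | methyl 3,5,6-trimethoxy-2,4-bis(methoxymethoxy)benzoate | COCOc1c(OC)c(OCOC)c(C(=O)OC)c(OC)c1OC | intermediate
10 | 1-bromo-4-(methoxymethoxy)benzene | COCOc1ccc(Br)cc1 | starting material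
11 | N,2-dimethoxy-N-methylacetamide | COCC(=O)N(C)OC | starting material
12 | [4-(methoxymethoxy)phenyl]lithium | [Li]c1ccc(OCOC)cc1 | intermediate (not isolated)
13 | 2-methoxy-1-[4-(methoxymethoxy)phenyl]ethan-1-one | COCOc1ccc(cc1)C(=O)COC | intermediate
14 | 2-methoxy-1-[4-(methoxymethoxy)phenyl]-3-[3,5,6-trimethoxy-2,4-bis(methoxymethoxy)phenyl]propane-1,3-dione (racemic) | COCOc1ccc(cc1)C(=O)C(OC)C(=O)c1c(OCOC)c(OC)c(OCOC)c(OC)c1OC | intermediate
15 | 1-(2,4-dihydroxy-3,5,6-trimethoxyphenyl)-3-(4-hydroxyphenyl)-2-methoxypropane-1,3-dione (racemic) | COC(C(=O)c1ccc(O)cc1)C(=O)c1c(O)c(OC)c(O)c(OC)c1OC | intermediate (not isolated)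
16 | 7-hydroxy-2-(4-hydroxyphenyl)-3,5,6,8-tetramethoxy-4H-chromen-4-one | COc1c(O)c(OC)c2oc(-c3ccc(O)cc3)c(OC)c(=O)c2c1OC | target

**Count and risks**

Total step count: 8. Longest linear sequence: 6 steps (steps 2, 3, 4, 5, 7 and 8, from dimethyl malonate 3).

Steps most likely to fail:

1. Step 4 (the proposed annulation). The enolate of 2 may fail to engage the weakly electrophilic acetal carbon of 6, and aldol self-condensation of the ketone or O-acylation to an α-pyrone may outrun carbon–carbon bond formation. The fallback takes ring A from the aromatic pool by known reactions. It branches from no numbered compound of the route, since none carries a preformed ring A. It sets out from commercial methyl 4-hydroxy-3,5-dimethoxybenzoate F1 and comes back to the route at 8. O-Benzylation (BnBr, K2CO3, DMF) should give methyl 4-(benzyloxy)-3,5-dimethoxybenzoate F2. Twofold electrophilic bromination of the two free ring positions (NBS, MeCN, 60 °C) should give methyl 4-(benzyloxy)-2,6-dibromo-3,5-dimethoxybenzoate F3. Ullmann-type methoxylation (NaOMe, CuBr cat., DMF–MeOH, 110 °C) should give methyl 4-(benzyloxy)-2,3,5,6-tetramethoxybenzoate F4. BCl3 (CH2Cl2, −78 °C to 0 °C) should then remove the benzyl group and, through chelation to the ester carbonyl, one of the two equivalent ortho methoxy groups, giving 8.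

2. Step 7 (crossed Claisen). Addition of the enolate to the ester flanked by two ortho substituents may be too slow, so that self-aldolisation of 13 and decomposition on prolonged heating take over. The fallback replaces acyl substitution by an aldol addition to a less hindered trigonal carbon and a later oxidation. It sets out from 9 (with 13 as partner) and comes back at 14. Reduction of 9 (LiAlH4, THF, 0 °C) should give [3,5,6-trimethoxy-2,4-bis(methoxymethoxy)phenyl]methanol F5. Benzylic oxidation (MnO2, CH2Cl2) should give 3,5,6-trimethoxy-2,4-bis(methoxymethoxy)benzaldehyde F6. Aldol addition of the lithium enolate of 13 (LiN(SiMe3)2, THF, −78 °C) should give 3-hydroxy-2-methoxy-1-[4-(methoxymethoxy)phenyl]-3-[3,5,6-trimethoxy-2,4-bis(methoxymethoxy)phenyl]propan-1-one F7 as a mixture of racemic diastereomers, which is of no consequence. Dess–Martin oxidation of the β-hydroxy ketone should give 14.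

3. Step 3 (sulfur-to-oxygen exchange). The second substitution may stall at the mixed O,S-acetal, because the first methoxy group lowers the electrophilicity of the alkene, or methoxide may add without elimination. The fallback activates the remaining sulfur as a sulfoxide. It sets out from 5 and comes back at 6. One equivalent of NaOMe (MeOH, 0 °C) should give dimethyl 2-[methoxy(methylsulfanyl)methylidene]propanedioate F8. Oxidation at sulfur (mCPBA, 1 equiv, CH2Cl2, 0 °C) should give dimethyl 2-[methanesulfinyl(methoxy)methylidene]propanedioate F9, racemic at sulfur. NaOMe (MeOH, 0 °C) should then displace the far better sulfinyl leaving group and give 6.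

**Further compounds**

F1 | step 4 | methyl 4-hydroxy-3,5-dimethoxybenzoate | COC(=O)c1cc(OC)c(O)c(OC)c1
F2 | step 4 | methyl 4-(benzyloxy)-3,5-dimethoxybenzoate | COC(=O)c1cc(OC)c(OCc2ccccc2)c(OC)c1
F3 | step 4 | methyl 4-(benzyloxy)-2,6-dibromo-3,5-dimethoxybenzoate | COC(=O)c1c(Br)c(OC)c(OCc2ccccc2)c(OC)c1Br
F4 | step 4 | methyl 4-(benzyloxy)-2,3,5,6-tetramethoxybenzoate | COC(=O)c1c(OC)c(OC)c(OCc2ccccc2)c(OC)c1OC
F5 | step 7 | [3,5,6-trimethoxy-2,4-bis(methoxymethoxy)phenyl]methanol | COCOc1c(OC)c(OCOC)c(CO)c(OC)c1OC
F6 | step 7 | 3,5,6-trimethoxy-2,4-bis(methoxymethoxy)benzaldehyde | COCOc1c(OC)c(OCOC)c(C=O)c(OC)c1OC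
F7 | step 7 | 3-hydroxy-2-methoxy-1-[4-(methoxymethoxy)phenyl]-3-[3,5,6-trimethoxy-2,4-bis(methoxymethoxy)phenyl]propan-1-one (mixture of racemic diastereomers) | COCOc1ccc(cc1)C(=O)C(OC)C(O)c1c(OCOC)c(OC)c(OCOC)c(OC)c1OC
F8 | step 3 | dimethyl 2-[methoxy(methylsulfanyl)methylidene]propanedioate | COC(SC)=C(C(=O)OC)C(=O)OC
F9 | step 3 | dimethyl 2-[methanesulfinyl(methoxy)methylidene]propanedioate (racemic at sulfur) | COC(=C(C(=O)OC)C(=O)OC)S(C)=O
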